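**Retrosynthetic overview**
- The C2–Br bond is traced back to a C2–CO2H group (ipso-bromodecarboxylation) and the C3–Br bond to electrophilic bromination. Both lead back to methyl 5,6-dibromo-1H-indole-2-carboxylate.
- In that ester the N1–C7a bond is cut. The pyrrole ring is the only ring built, and it closes when a vinyl nitrene from methyl (Z)-2-azido-3-(3,4-dibromophenyl)acrylate attacks an aryl C–H.
- The azidoacrylate comes from joining the future C2 and C3 by condensing 3,4-dibromobenzaldehyde with methyl azidoacetate.
- Structural feature: C5–Br, C6–Br, C4–H and C7–H of the benzo ring map onto a nitrogen-free 3,4-dibromophenyl ring. N1 can therefore be attached last, at C7a (the ortho C–H para to the C5 bromine), while C2 carries an ester as a placeholder for bromine.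
- Ring order: the benzene ring is bought and the pyrrole ring is closed in step 2.

Key step: step 2

Assumption: methyl azidoacetate is purchased and handled cold, in solution and behind a shield, as a low-molecular-weight azide. The target is achiral, so the only stereochemical element on the route is the Z geometry of the azidoacrylate.

Step 1
Reactants: 1 3,4-dibromobenzaldehyde; 2 methyl azidoacetate
Product: 4 methyl (Z)-2-azido-3-(3,4-dibromophenyl)acrylate, via aldol adduct 3 (not isolated)
Conditions: NaOMe (3 equiv), 2 (3 equiv), MeOH, −10 °C → 5 °C; poured onto ice-water, solid filtered off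
Reagents that add atoms: none
Why: In this Knoevenagel-type aldol condensation the azidoacetate enolate adds to the non-enolisable, electron-poor aldehyde, adduct 3 loses hydroxide by E1cB, the Z alkene results because the aryl group settles trans to the ester, and the low temperature spares the azide and the aryl bromides.

Step 2
Reactants: 4 methyl (Z)-2-azido-3-(3,4-dibromophenyl)acrylate
Product: 6 methyl 5,6-dibromo-1H-indole-2-carboxylate, via 2H-azirine 5 (not isolated)
Conditions: slow addition to refluxing xylenes, 140 °C, about 0.05 M, until N2 evolution ends; chromatography, then recrystallisation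
Reagents that add atoms: none
Why: At 140 °C compound 4 loses N2 to give azirine 5, which equilibrates thermally with the singlet vinyl nitrene. The nitrene nitrogen is held cis to the aryl group by the Z geometry and bonds to an ortho carbon in a 6π 1,5-electrocyclisation, which makes N1–C7a and closes the five-membered pyrrole ring (N1, C2, C3, C3a, C7a); a [1,5]-hydrogen shift from C7a to N1 then restores the benzene ring. This is the Hemetsberger–Knittel indole synthesis, a known thermal reaction of 2-azidocinnamates, and it leaves no stereocentre in the product because the sp3 carbon of 5 becomes planar C3. The step needs site selectivity between the two ortho carbons of the aryl ring: C6' (para to the 3'-bromine, next to a C–H) is wanted and C2' (between the side chain and the 3'-bromine) is not. The 3'-bromine, pushed toward C2' by the buttressing 4'-bromine, crowds that site and deactivates it most strongly by induction, so closure at C6' should prevail; the preference is expected to be moderate, which is why the crystalline ester is purified at this stage. No metal, base or reductant is present, so both C–Br bonds persist, and high dilution suppresses bimolecular decay of the azirine.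

Step 3
Reactants: 6 methyl 5,6-dibromo-1H-indole-2-carboxylate
Product: 7 methyl 3,5,6-tribromo-1H-indole-2-carboxylate
Conditions: NBS (1.05 equiv), DMF, 0 °C → rt, dark; precipitated with water
Reagents that add atoms: N-bromosuccinimide, O=C1CCC(=O)N1Br
Why: In this electrophilic aromatic substitution C3 is the enamine-type carbon and the only strongly nucleophilic position left on an indole deactivated by the C2 ester and two benzo bromines, so one equivalent of NBS should brominate only there.

Step 4
Reactants: 7 methyl 3,5,6-tribromo-1H-indole-2-carboxylate
Product: 8 3,5,6-tribromo-1H-indole-2-carboxylic acid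
Conditions: LiOH (3 equiv), THF/MeOH/H2O, rt → 40 °C; then 1 M HCl, 0 °C, pH 2, solid filtered off and dried
Reagents that add atoms: lithium hydroxide, [Li+].[OH-]
Why: In this saponification (acyl-oxygen ester hydrolysis) hydroxide attacks only the ester carbonyl, the three sp2 C–Br bonds are inert to aqueous LiOH at this temperature, and the acid precipitates on acidification.

Step 5
Reactants: 8 3,5,6-tribromo-1H-indole-2-carboxylic acid
Product: 9 2,3,5,6-tetrabromo-1H-indole
Conditions: NBS (1.05 equiv), LiOAc (0.2 equiv), dry DMF, 0 °C → 40 °C, dark
Reagents that add atoms: N-bromosuccinimide, O=C1CCC(=O)N1Br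
Why: In this ipso-bromodecarboxylation (a Hunsdiecker-type halodecarboxylation known for pyrrole- and indole-2-carboxylic acids) the carboxylate of 8 takes up electrophilic bromine at the C2=C3 enamine unit, either directly at C2 or at C3 followed by a 1,2-bromine shift, loss of CO2 from C2 re-aromatises the pyrrole ring, the succinimide anion regenerates the carboxylate, and the dry medium keeps water from intercepting the bromoindolenine stage.

**Compound list**
1 | 3,4-dibromobenzaldehyde | O=Cc1ccc(Br)c(Br)c1 | starting material
2 | methyl azidoacetate | COC(=O)CN=[N+]=[N-] | starting material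
3 | methyl 2-azido-3-(3,4-dibromophenyl)-3-hydroxypropanoate (aldol adduct, racemic mixture of diastereomers) | COC(=O)C(N=[N+]=[N-])C(O)c1ccc(Br)c(Br)c1 | intermediate
4 | methyl (Z)-2-azido-3-(3,4-dibromophenyl)acrylate | COC(=O)/C(N=[N+]=[N-])=C/c1ccc(Br)c(Br)c1 | intermediate
5 | methyl 2-(3,4-dibromophenyl)-2H-azirine-3-carboxylate (racemic) | COC(=O)C1=NC1c1ccc(Br)c(Br)c1 | intermediate
6 | methyl 5,6-dibromo-1H-indole-2-carboxylate | COC(=O)c1cc2cc(Br)c(Br)cc2[nH]1 | intermediate
7 | methyl 3,5,6-tribromo-1H-indole-2-carboxylate | COC(=O)c1[nH]c2cc(Br)c(Br)cc2c1Br | intermediate
8 | 3,5,6-tribromo-1H-indole-2-carboxylic acid | OC(=O)c1[nH]c2cc(Br)c(Br)cc2c1Br | intermediate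
9 | 2,3,5,6-tetrabromo-1H-indole | Brc1cc2[nH]c(Br)c(Br)c2cc1Br | target

Total step count: 5. Longest linear sequence: 5.

**Steps most likely to fail**

1. Step 2 (key step). The risks are closure at the bromine-flanked ortho carbon in competition with the wanted site, so that material is lost in the separation, and bimolecular decay of the azirine. The fallback fixes the position of nitrogen on the ring before any ring is closed. It sets out from 1. Nitration with HNO3/H2SO4 at 0 °C, directed para to the 3-bromine, should give 4,5-dibromo-2-nitrobenzaldehyde F1, and isomers can be removed at this cheap stage. Wittig olefination with Ph3P=CHCO2Me in toluene should give methyl (E)-3-(4,5-dibromo-2-nitrophenyl)acrylate F2. Cadogan–Sundberg reductive cyclisation with P(OEt)3 at 160 °C then forms N1–C2 in place of N1–C7a, and the fallback returns to the route at 6.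

2. Step 5. The risks are sluggish ipso attack on a pyrrole ring deactivated by three bromines and oxidative capture of the bromoindolenine stage by traces of water. The fallback separates loss of CO2 from bromination. It sets out from 6. Saponification with LiOH in THF/MeOH/H2O should give 5,6-dibromo-1H-indole-2-carboxylic acid F3. Protodecarboxylation with Ag2CO3 (10 mol %) and AcOH in DMSO at 120 °C, which leaves aryl bromides alone, should give 5,6-dibromo-1H-indole F4. NBS (2 equiv) on silica gel in CH2Cl2 then brominates C3 to give 3,5,6-tribromo-1H-indole F5, which is not isolated and is brominated at C2 in the same flask. The fallback returns to the route at 9.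

3. Step 1. The risks are base-induced loss of N2 from the azidoacetate enolate outrunning the aldol addition and stalling at the aldol stage without elimination. The fallback avoids the azidoacetate enolate altogether. It sets out from 1. Wittig olefination with Ph3P=CHCO2Me should give methyl (E)-3-(3,4-dibromophenyl)acrylate F6. Anti addition of Br2 in CH2Cl2 at 0 °C should give racemic methyl (2RS,3SR)-2,3-dibromo-3-(3,4-dibromophenyl)propanoate F7. NaN3 (3 equiv) in DMF at rt replaces bromide by azide and eliminates the β-leaving group by E1cB, as is known for dibromides of chalcones and acrylates. The fallback returns to the route at 4.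

**Further compounds**
F1 | step 2 | 4,5-dibromo-2-nitrobenzaldehyde | O=Cc1cc(Br)c(Br)cc1[N+](=O)[O-]
F2 | step 2 | methyl (E)-3-(4,5-dibromo-2-nitrophenyl)acrylate | COC(=O)/C=C/c1cc(Br)c(Br)cc1[N+](=O)[O-]
F3 | step 5 | 5,6-dibromo-1H-indole-2-carboxylic acid | OC(=O)c1cc2cc(Br)c(Br)cc2[nH]1
F4 | step 5 | 5,6-dibromo-1H-indole | Brc1cc2cc[nH]c2cc1Br
F5 | step 5 | 3,5,6-tribromo-1H-indole | Brc1cc2[nH]cc(Br)c2cc1Br
F6 | step 1 | methyl (E)-3-(3,4-dibromophenyl)acrylate | COC(=O)/C=C/c1ccc(Br)c(Br)c1
F7 | step 1 | methyl (2RS,3SR)-2,3-dibromo-3-(3,4-dibromophenyl)propanoate (racemic, one enantiomer drawn) | COC(=O)[C@H](Br)[C@H](Br)c1ccc(Br)c(Br)c1
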